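**Retrosynthetic overview** (germacrane numbering; target = 29, (1S,6R,8S,4Z))
1. Ten-membered ring, formed last: C1–C10 by Ni/Cr-catalysed alkenyl iodide–aldehyde (Nozaki–Hiyama–Kishi) macrocyclisation of seco-iodide 27, setting C1 with both acetates already in place.
2. Butenolide, formed first: Ni(0)-catalysed carbonylative [2+2+1] of Z-enal 10, alkyne 23 and CO makes C6–C7, C11–C12 and the lactone C–O bond and sets C6.
3. Alkyne 23 (C7–C11, C13, C14; C8 centre): asymmetric allylboration of ynal 14 (from propargyl alcohol) with 2-silylallyl bromide 18; the vinylsilane is the masked C10 iodide.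
4. Enal 10 (C1–C6, C15): syn-carbocupration of propyne with the acrolein-derived acetal Grignard fixes the 4Z olefin; formylation adds C6.

The facial sense of the chiral ligands in steps 10 and 14 is to be established on a first run.

**Step 1**
Reactants: 1 acrolein
Product: 3 2-(2-bromoethyl)-1,3-dioxolane, via 3-bromopropanal 2 (not isolated)
Conditions: HBr (g), CH2Cl2, 0 °C; then HOCH2CH2OH, TsOH (cat.), rt
Reagents that add atoms: hydrogen bromide, Br; ethylene glycol, OCCO
Why: Conjugate addition of HBr to the enal followed by in situ acetalisation is a standard one-pot preparation of this bromoacetal; no stereocentre.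

**Step 2**
Reactants: 3 2-(2-bromoethyl)-1,3-dioxolane; 4 propyne
Product: 8 2-[(3Z)-4-iodo-3-methylbut-3-en-1-yl]-1,3-dioxolane, via Grignard reagent 5 (not isolated), via alkylcopper 6 (not isolated), via alkenylcopper 7 (not isolated)
Conditions: Mg, THF, 25 °C; CuBr·SMe2, Et2O/Me2S, −45 °C; propyne, −25 °C; I2, −50 → 0 °C
Reagents that add atoms: iodine, II
Why: Normant syn-carbocupration puts the alkyl group on the internal carbon and copper on the terminal carbon on the same face, and iodinolysis with retention gives the Z-iodide that fixes the 4Z geometry (C3 cis to the future C6).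

**Step 3**
Reactants: 8 2-[(3Z)-4-iodo-3-methylbut-3-en-1-yl]-1,3-dioxolane
Product: 10 (2Z)-5-(1,3-dioxolan-2-yl)-3-methylpent-2-enal, via alkenyllithium 9 (not isolated)
Conditions: t-BuLi (2.1 equiv), Et2O, −78 °C; DMF, −78 → −20 °C; aq. KH2PO4
Reagents that add atoms: N,N-dimethylformamide, CN(C)C=O
Why: Iodine–lithium exchange and formylation with DMF both go with retention of the Z geometry, and the buffered quench avoids Z→E isomerisation of the enal.

**Step 4**
Reactants: 11 propargyl alcohol
Product: 12 triethyl(prop-2-yn-1-yloxy)silane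
Conditions: TESCl, imidazole, CH2Cl2, 0 °C
Reagents that add atoms: chlorotriethylsilane, CC[Si](Cl)(CC)CC
Why: Routine silylation of a primary alcohol; TES is chosen so that it later falls off together with the acetal.

**Step 5**
Reactants: 12 triethyl(prop-2-yn-1-yloxy)silane
Product: 14 4-[(triethylsilyl)oxy]but-2-ynal, via lithium acetylide 13 (not isolated)
Conditions: n-BuLi, THF, −78 °C; DMF; reverse quench into aq. KH2PO4
Reagents that add atoms: N,N-dimethylformamide, CN(C)C=O
Why: Formylation of a lithium acetylide with DMF and a reverse phosphate quench is a reliable route to ynals; no stereocentre.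

**Step 6**
Reactants: 15 (1-bromovinyl)trimethylsilane
Product: 17 2-(trimethylsilyl)prop-2-en-1-ol, via vinyl Grignard reagent 16 (not isolated)
Conditions: Mg, THF, reflux; (CH2O)n, 0 °C → rt; aq. NH4Cl
Reagents that add atoms: paraformaldehyde (formaldehyde), C=O
Why: Grignard formation from the α-bromovinylsilane and 1,2-addition to formaldehyde; no stereocentre.

**Step 7**
Reactants: 17 2-(trimethylsilyl)prop-2-en-1-ol
Product: 18 3-bromo-2-(trimethylsilyl)prop-1-ene
Conditions: CBr4, PPh3, CH2Cl2, 0 °C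
Reagents that add atoms: carbon tetrabromide, BrC(Br)(Br)Br
Why: Appel bromination of a primary allylic alcohol under neutral conditions leaves the vinylsilane untouched.

**Step 8**
Reactants: 18 3-bromo-2-(trimethylsilyl)prop-1-ene; 14 4-[(triethylsilyl)oxy]but-2-ynal
Product: 22 (4S)-1-[(triethylsilyl)oxy]-6-(trimethylsilyl)hept-6-en-2-yn-4-ol, via allyl Grignard reagent 19 (not isolated), via allylborane 20 (not isolated), via borinate 21 (not isolated)
Conditions: Mg, Et2O, 0 °C; (−)-Ipc2BOMe, −78 → 25 °C; 14, −78 °C, 3 h; then 3 M NaOAc, 30 % H2O2, rt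
Reagents that add atoms: none
Why: Brown asymmetric allylboration: the 2-substituted allyl–B(Ipc)2 reagent from (+)-α-pinene adds through a chair Zimmerman–Traxler transition state to the Si face of the ynal, giving the (S)-carbinol (C8) in the same sense as with aryl aldehydes.

**Step 9**
Reactants: 22 (4S)-1-[(triethylsilyl)oxy]-6-(trimethylsilyl)hept-6-en-2-yn-4-ol
Product: 23 (4S)-1,4-bis[(triethylsilyl)oxy]-6-(trimethylsilyl)hept-6-en-2-yne
Conditions: TESCl, imidazole, DMAP (cat.), CH2Cl2, 0 °C
Reagents that add atoms: chlorotriethylsilane, CC[Si](Cl)(CC)CC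
Why: Silylation of the propargylic alcohol removes the free OH before the nickel step; the C8 centre is not touched.

**Step 10**
Reactants: 10 (2Z)-5-(1,3-dioxolan-2-yl)-3-methylpent-2-enal; 23 (4S)-1,4-bis[(triethylsilyl)oxy]-6-(trimethylsilyl)hept-6-en-2-yne
Product: 24 (5R)-5-[(1Z)-4-(1,3-dioxolan-2-yl)-2-methylbut-1-en-1-yl]-3-{[(triethylsilyl)oxy]methyl}-4-[(1S)-1-[(triethylsilyl)oxy]-3-(trimethylsilyl)but-3-en-1-yl]furan-2(5H)-one
Conditions: Ni(cod)2 (10 mol %), L* (12 mol %, using the enantiomer that gives 6R; L* = trans-1,3-bis[2,6-bis(diphenylmethyl)-4-methylphenyl]-4,5-diphenylimidazolidin-2-ylidene), CO (1.3 equiv, fed over 10 h as 2 % CO in Ar), toluene, 50 °C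
Reagents that add atoms: carbon monoxide, [C-]#[O+]
Why: Proposed new method: a Ni(0)-catalysed intermolecular oxa-[2+2+1] (hetero-Pauson–Khand) annulation in which oxidative cyclisation of aldehyde 10 and alkyne 23 on Ni(0)–NHC gives an oxanickelacyclopentene, the very bulky NHC placing the larger branched alkyne substituent (C8) next to the new C6–C7 bond and its chiral pocket exposing the Si face of the aldehyde (6R), after which CO inserts into the Ni–C11 bond and C–O reductive elimination releases the butenolide and Ni(0), the slow CO feed keeping nickel from resting as Ni(CO)n and the β,β-disubstituted enal blocking the competing conjugate [3+2] mode; the closest known reactions are the Ni/NHC reductive aldehyde–alkyne coupling (same metallacycle, ligand-controlled regio- and enantioselectivity), the Ni-catalysed carbonylative [2+2+1] of imines with alkynes to γ-lactams, and the intramolecular Ti-, Ru- and Mo-based hetero-Pauson–Khand reactions.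

**Step 11**
Reactants: 24 the butenolide from step 10
Product: 25 (4Z)-5-{(2R)-4-(hydroxymethyl)-3-[(1S)-1-hydroxy-3-(trimethylsilyl)but-3-en-1-yl]-5-oxo-2,5-dihydrofuran-2-yl}-4-methylpent-4-enal
Conditions: PPTS (0.3 equiv), acetone/H2O 10:1, 50 °C
Reagents that add atoms: water, O
Why: Mild acid solvolysis cleaves both TES ethers and hydrolyses the dioxolane in one operation, while the vinylsilane and the allylic lactone are stable to PPTS.

**Step 12**
Reactants: 25 the diol aldehyde from step 11
Product: 26 (1S)-1-{(2R)-4-(acetoxymethyl)-2-[(1Z)-2-methyl-5-oxopent-1-en-1-yl]-5-oxo-2,5-dihydrofuran-3-yl}-3-(trimethylsilyl)but-3-en-1-yl acetate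
Conditions: Ac2O, pyridine, CH2Cl2, 0 °C → rt
Reagents that add atoms: acetic anhydride, CC(=O)OC(C)=O
Why: Acylation of the primary (C13) and secondary (C8) allylic alcohols; the aldehyde is inert in the absence of DMAP.

**Step 13**
Reactants: 26 the diacetate vinylsilane from step 12
Product: 27 (1S)-1-{(2R)-4-(acetoxymethyl)-2-[(1Z)-2-methyl-5-oxopent-1-en-1-yl]-5-oxo-2,5-dihydrofuran-3-yl}-3-iodobut-3-en-1-yl acetate
Conditions: NIS (1.3 equiv), MeCN/ClCH2CN 4:1, 0 °C → rt
Reagents that add atoms: N-iodosuccinimide, O=C1CCC(=O)N1I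
Why: Electrophilic ipso-iododesilylation of the 2-silyl-1-alkene through the β-silyl cation is the standard entry to 2-iodo-1-alkenes for Ni/Cr couplings, and the trisubstituted olefin is deactivated by the allylic lactone oxygen.

**Step 14**
Reactants: 27 the seco-iodide from step 13
Product: 29 8α,13-diacetoxy-1α-hydroxygermacra-4,7(11),10(14)-trien-6α,12-olide (target), via O-trimethylsilyl ether 28 (not isolated)
Conditions: CrCl2 (15 mol %), N-[2-(4-isopropyl-4,5-dihydrooxazol-2-yl)-6-methoxyphenyl]methanesulfonamide (17 mol %, as whichever enantiomer delivers 1S), Et3N (20 mol %), NiCl2 (3 mol %), Mn (3 equiv), TMSCl (3 equiv), THF/MeCN, rt, syringe pump to 2 mM; then 0.5 M HCl, THF, 0 °C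
Reagents that add atoms: none
Why: Ni/Cr-catalysed Nozaki–Hiyama–Kishi alkenylation, in which Ni(0) inserts into the C–I bond, the alkenyl group passes to Cr(III) and adds to the tethered aldehyde while Mn/TMSCl turn chromium over; the sulfonamide-bound chromium delivers the alkenyl group to the Re face of C1 (1S), and the Z-olefin and butenolide pre-organise the chain for ten-membered ring closure at high dilution.

**Compound list**
1 | acrolein | C=CC=O | starting material
2 | 3-bromopropanal | O=CCCBr | intermediate (not isolated)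
3 | 2-(2-bromoethyl)-1,3-dioxolane | BrCCC1OCCO1 | intermediate
4 | propyne | CC#C | starting material
5 | [2-(1,3-dioxolan-2-yl)ethyl]magnesium bromide | Br[Mg]CCC1OCCO1 | intermediate (not isolated)
6 | [2-(1,3-dioxolan-2-yl)ethyl]copper (MgBr2 complex, drawn as RCu) | [Cu]CCC1OCCO1 | intermediate (not isolated)
7 | [(1Z)-4-(1,3-dioxolan-2-yl)-2-methylbut-1-en-1-yl]copper | [Cu]/C=C(/C)CCC1OCCO1 | intermediate (not isolated)
8 | 2-[(3Z)-4-iodo-3-methylbut-3-en-1-yl]-1,3-dioxolane | I/C=C(/C)CCC1OCCO1 | intermediate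
9 | [(1Z)-4-(1,3-dioxolan-2-yl)-2-methylbut-1-en-1-yl]lithium | [Li]/C=C(/C)CCC1OCCO1 | intermediate (not isolated)
10 | (2Z)-5-(1,3-dioxolan-2-yl)-3-methylpent-2-enal | O=C/C=C(/C)CCC1OCCO1 | intermediate
11 | propargyl alcohol | C#CCO | starting material
12 | triethyl(prop-2-yn-1-yloxy)silane | C#CCO[Si](CC)(CC)CC | intermediate
13 | lithium 3-[(triethylsilyl)oxy]prop-1-yn-1-ide | [Li]C#CCO[Si](CC)(CC)CC | intermediate (not isolated)
14 | 4-[(triethylsilyl)oxy]but-2-ynal | O=CC#CCO[Si](CC)(CC)CC | intermediate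
15 | (1-bromovinyl)trimethylsilane | C=C(Br)[Si](C)(C)C | starting material
16 | [1-(trimethylsilyl)vinyl]magnesium bromide | C=C([Mg]Br)[Si](C)(C)C | intermediate (not isolated)
17 | 2-(trimethylsilyl)prop-2-en-1-ol | C=C(CO)[Si](C)(C)C | intermediate
18 | 3-bromo-2-(trimethylsilyl)prop-1-ene | C=C(CBr)[Si](C)(C)C | intermediate
19 | [2-(trimethylsilyl)prop-2-en-1-yl]magnesium bromide | C=C(C[Mg]Br)[Si](C)(C)C | intermediate (not isolated)
20 | B-[2-(trimethylsilyl)prop-2-en-1-yl]diisopinocampheylborane (Ipc from (+)-α-pinene) | C=C([Si](C)(C)C)CB([C@@H]1C[C@@H]2C[C@H]([C@H]1C)C2(C)C)[C@@H]1C[C@@H]2C[C@H]([C@H]1C)C2(C)C | intermediate (not isolated)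
21 | diisopinocampheylborinate ester of 22 | C=C([Si](C)(C)C)C[C@H](OB([C@@H]1C[C@@H]2C[C@H]([C@H]1C)C2(C)C)[C@@H]1C[C@@H]2C[C@H]([C@H]1C)C2(C)C)C#CCO[Si](CC)(CC)CC | intermediate (not isolated)
22 | (4S)-1-[(triethylsilyl)oxy]-6-(trimethylsilyl)hept-6-en-2-yn-4-ol | C=C([Si](C)(C)C)C[C@H](O)C#CCO[Si](CC)(CC)CC | intermediate
23 | (4S)-1,4-bis[(triethylsilyl)oxy]-6-(trimethylsilyl)hept-6-en-2-yne | C=C([Si](C)(C)C)C[C@H](O[Si](CC)(CC)CC)C#CCO[Si](CC)(CC)CC | intermediate
24 | (5R)-5-[(1Z)-4-(1,3-dioxolan-2-yl)-2-methylbut-1-en-1-yl]-3-{[(triethylsilyl)oxy]methyl}-4-[(1S)-1-[(triethylsilyl)oxy]-3-(trimethylsilyl)but-3-en-1-yl]furan-2(5H)-one | C=C([Si](C)(C)C)C[C@H](O[Si](CC)(CC)CC)C1=C(CO[Si](CC)(CC)CC)C(=O)O[C@@H]1/C=C(/C)CCC1OCCO1 | intermediate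
25 | (4Z)-5-{(2R)-4-(hydroxymethyl)-3-[(1S)-1-hydroxy-3-(trimethylsilyl)but-3-en-1-yl]-5-oxo-2,5-dihydrofuran-2-yl}-4-methylpent-4-enal | C=C([Si](C)(C)C)C[C@H](O)C1=C(CO)C(=O)O[C@@H]1/C=C(/C)CCC=O | intermediate
26 | (1S)-1-{(2R)-4-(acetoxymethyl)-2-[(1Z)-2-methyl-5-oxopent-1-en-1-yl]-5-oxo-2,5-dihydrofuran-3-yl}-3-(trimethylsilyl)but-3-en-1-yl acetate | C=C([Si](C)(C)C)C[C@H](OC(C)=O)C1=C(COC(C)=O)C(=O)O[C@@H]1/C=C(/C)CCC=O | intermediate
27 | (1S)-1-{(2R)-4-(acetoxymethyl)-2-[(1Z)-2-methyl-5-oxopent-1-en-1-yl]-5-oxo-2,5-dihydrofuran-3-yl}-3-iodobut-3-en-1-yl acetate | C=C(I)C[C@H](OC(C)=O)C1=C(COC(C)=O)C(=O)O[C@@H]1/C=C(/C)CCC=O | intermediate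
28 | 1-O-trimethylsilyl ether of 29 | C=C1C[C@H](OC(C)=O)C2=C(COC(C)=O)C(=O)O[C@@H]2/C=C(/C)CC[C@@H]1O[Si](C)(C)C | intermediate (not isolated)
29 | 8α,13-diacetoxy-1α-hydroxygermacra-4,7(11),10(14)-trien-6α,12-olide, (1S,6R,8S,4Z) | C=C1C[C@H](OC(C)=O)C2=C(COC(C)=O)C(=O)O[C@@H]2/C=C(/C)CC[C@@H]1O | target

**Step count and risks**
Total: 14 steps. Longest linear sequence: 9 steps (4, 5, 8, 9, 10, 11, 12, 13, 14; the branch 6, 7, 8–14 is equally long; the enal branch 1–3 plus 10–14 is 8).

Steps most likely to fail: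

Step 10 (the new annulation). Risks are the regiochemistry at the alkyne, the face selectivity at C6, Tishchenko or trimerisation side reactions, and nickel poisoning by CO. The fallback uses known chemistry, sets out from 23 and comes back at 24. Alkyne 23 is converted into its titanium–alkyne complex (Ti(OiPr)4, 2 i-PrMgCl, Et2O, −78 → −50 °C, kept cold to avoid loss of the propargylic silyloxy groups). CO2 carboxylates the less hindered acetylenic carbon (C11), and I2 cleaves the remaining C7–Ti bond with retention to give (2Z,4S)-3-iodo-4-[(triethylsilyl)oxy]-2-{[(triethylsilyl)oxy]methyl}-6-(trimethylsilyl)hepta-2,6-dienoic acid F1. TMSCHN2 in toluene/MeOH gives methyl (2Z,4S)-3-iodo-4-[(triethylsilyl)oxy]-2-{[(triethylsilyl)oxy]methyl}-6-(trimethylsilyl)hepta-2,6-dienoate F2. A Nozaki–Hiyama–Kishi coupling of this β-iodo enoate with enal 10 (CrCl2, cat. NiCl2, DMF/THF, rt; chiral sulfonamide on chromium or chromatographic separation for C6) gives a chromium alkoxide that lactonises onto the cis ester, which is compound 24.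

Step 14 (macrocyclisation). Risks are oligomerisation and the wrong C1 configuration. The fallback sets out from 27 and comes back at 29. A ligand-free Nozaki–Hiyama–Kishi closure (excess CrCl2, cat. NiCl2, DMSO/THF, 2 mM) gives 29 together with its C1 epimer, (1R)-8α,13-diacetoxy-1-hydroxygermacra-4,7(11),10(14)-trien-6α,12-olide F3. The mixture is oxidised with Dess–Martin periodinane to 8α,13-diacetoxy-1-oxogermacra-4,7(11),10(14)-trien-6α,12-olide F4. Reagent-controlled 1,2-reduction of this enone ((R)-Me-CBS, catecholborane, −78 °C, the alkenyl side acting as the large group) then sets 1S and returns to 29, so the centre is made by ketone reduction instead of by C–C bond formation.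

Step 8 (allylboration with an untested 2-silylallyl borane on a base-sensitive ynal). The fallback sets out from 18 and 14 and comes back at 23. A chromium-catalysed enantioselective Nozaki–Hiyama allylation (CrCl3·3THF with a chiral tridentate bis(oxazolinyl)carbazole ligand, 5 mol %, Mn, i-Pr2NEt, TESCl as turnover reagent, THF, rt) joins 18 and 14 and releases the C8 carbinol directly as its triethylsilyl ether, which is compound 23, so steps 8 and 9 are replaced by one catalytic step; no new compound is made (none F0).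

**Further compounds**
F1 | step 10 | (2Z,4S)-3-iodo-4-[(triethylsilyl)oxy]-2-{[(triethylsilyl)oxy]methyl}-6-(trimethylsilyl)hepta-2,6-dienoic acid | OC(=O)/C(CO[Si](CC)(CC)CC)=C(\I)[C@@H](O[Si](CC)(CC)CC)CC(=C)[Si](C)(C)C
F2 | step 10 | methyl (2Z,4S)-3-iodo-4-[(triethylsilyl)oxy]-2-{[(triethylsilyl)oxy]methyl}-6-(trimethylsilyl)hepta-2,6-dienoate | COC(=O)/C(CO[Si](CC)(CC)CC)=C(\I)[C@@H](O[Si](CC)(CC)CC)CC(=C)[Si](C)(C)C
F3 | step 14 | (1R)-8α,13-diacetoxy-1-hydroxygermacra-4,7(11),10(14)-trien-6α,12-olide (C1 epimer of 29) | C=C1C[C@H](OC(C)=O)C2=C(COC(C)=O)C(=O)O[C@@H]2/C=C(/C)CC[C@H]1O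
F4 | step 14 | 8α,13-diacetoxy-1-oxogermacra-4,7(11),10(14)-trien-6α,12-olide | C=C1C[C@H](OC(C)=O)C2=C(COC(C)=O)C(=O)O[C@@H]2/C=C(/C)CCC1=O
F0 | step 8 | none | none
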